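**Plan** (germacranolide numbering: C1 ring ketone, C2=C3, C4(C15)=C5, C6 lactone O–CH, C7, C8 tiglate carbinol, C9, C10(C14), C11(=C13)–C12 lactone carbonyl)
1. Cuts: O–C3 of the furanone (last ring), C1–C2 (ten-membered carbocycle), C7–C8, C11–C12 (lactone ring), C3–C4, and the C8 ester.
2. Forward: Z-enyne enal → butenolide (lactone ring) → Barbier union with a C8–C10/C1 aldehyde giving the trans α-methylene lactone → tiglate → Nozaki–Hiyama–Kishi closure of the carbocycle → oxidation and transannular cycloisomerisation to the furanone → PMB removal.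
3. Stereochemistry: C6 from a zinc–ProPhenol alkynylation; C7 and C8 relayed from C6 in the Barbier step; C10 from (S)-2-methylglycidol; C4=C5 geometry from hydroxyl-directed hydroalumination–iodination; tiglate geometry from tiglic acid.
4. Enabling feature: the ring (O, C3, C2, C1, C10) is the cyclodehydrated form of a 10-hydroxy-1,3-dione, the biogenetic 3,10-hemiketal pattern. Its dehydrated equivalent, a C1-keto C2≡C3 alkyne with the free C10 hydroxyl 1,4 to C3, can be held in the ten-membered ring C1–C10, and forming O–C3 takes the bent triple bond out of that ring.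

Key step: step 18

Assumption: the facial sense of the zinc–ProPhenol alkynylation in step 5 is taken from the model established for enals (the (S,S) ligand giving the 4R carbinol); should the opposite carbinol form, the antipodal ligand would be used.

Step 1
Reactants: 1 but-2-yne-1,4-diol
Product: 2 4-[(4-methoxybenzyl)oxy]but-2-yn-1-ol
Conditions: NaH (1 equiv), PMBCl, Bu4NI (cat.), THF/DMF, 0 °C to rt; diol in threefold excess
Reagents that add atoms: 4-methoxybenzyl chloride, COc1ccc(CCl)cc1
Why: Williamson etherification of the monoalkoxide, the excess of the symmetrical diol keeping bis-alkylation low.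

Step 2
Reactants: 2 4-[(4-methoxybenzyl)oxy]but-2-yn-1-ol
Product: 4 (Z)-3-iodo-4-[(4-methoxybenzyl)oxy]but-2-en-1-ol, via cyclic sodium vinylalanate 3 (not isolated)
Conditions: NaAlH2(OCH2CH2OMe)2, THF, 0 °C; then I2, THF, −78 °C
Reagents that add atoms: iodine, [I][I]; sodium bis(2-methoxyethoxy)aluminium dihydride, [Na+].COCCO[AlH2-]OCCOC (its atoms stay in intermediate 3 only)
Why: Hydroxyl-directed trans-hydroalumination places hydride on C-2 and aluminium on C-3 in a five-membered alkoxy-alanate, and iodinolysis with retention should give the Z iodide that fixes the C4=C5 geometry of the target.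

Step 3
Reactants: 4 (Z)-3-iodo-4-[(4-methoxybenzyl)oxy]but-2-en-1-ol; 5 ethynyltrimethylsilane
Product: 6 (E)-3-{[(4-methoxybenzyl)oxy]methyl}-5-(trimethylsilyl)pent-2-en-4-yn-1-ol (alkyne cis to the CH2OH carbon)
Conditions: Pd(PPh3)2Cl2 (3 mol %), CuI (6 mol %), Et3N, THF, rt
Reagents that add atoms: none
Why: Sonogashira coupling of the vinyl iodide proceeds with retention of alkene geometry and tolerates the free allylic alcohol at room temperature.

Step 4
Reactants: 6 (E)-3-{[(4-methoxybenzyl)oxy]methyl}-5-(trimethylsilyl)pent-2-en-4-yn-1-ol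
Product: 7 (E)-3-{[(4-methoxybenzyl)oxy]methyl}-5-(trimethylsilyl)pent-2-en-4-ynal (CHO cis to the alkyne)
Conditions: Dess–Martin periodinane, CH2Cl2, 0 °C
Reagents that add atoms: none
Why: Dess–Martin oxidation of the allylic alcohol is fast and non-basic, so the enal should form without isomerisation of the double bond or cyclisation of the cis-enynol.

Step 5
Reactants: 7 (E)-3-{[(4-methoxybenzyl)oxy]methyl}-5-(trimethylsilyl)pent-2-en-4-ynal; 8 tert-butyldimethyl(prop-2-yn-1-yloxy)silane
Product: 9 (4R,5E)-1-[(tert-butyldimethylsilyl)oxy]-6-{[(4-methoxybenzyl)oxy]methyl}-8-(trimethylsilyl)oct-5-ene-2,7-diyn-4-ol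
Conditions: Me2Zn (3 equiv), (S,S)-ProPhenol (20 mol %), Ph3PO (40 mol %), toluene, 0 °C
Reagents that add atoms: none
Why: Zinc–ProPhenol catalysed enantioselective alkynylation of an enal, in which the dinuclear zinc complex should deliver the alkynylzinc to one aldehyde face and so set C-6 as the R carbinol.

Step 6
Reactants: 9 (4R,5E)-1-[(tert-butyldimethylsilyl)oxy]-6-{[(4-methoxybenzyl)oxy]methyl}-8-(trimethylsilyl)oct-5-ene-2,7-diyn-4-ol
Product: 11 (2Z,4R,5E)-1-[(tert-butyldimethylsilyl)oxy]-2-iodo-6-{[(4-methoxybenzyl)oxy]methyl}-8-(trimethylsilyl)octa-2,5-dien-7-yn-4-ol, via cyclic sodium vinylalanate 10 (not isolated)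
Conditions: NaAlH2(OCH2CH2OMe)2, THF, −20 °C to 0 °C; then I2, THF, −78 °C
Reagents that add atoms: iodine, [I][I]; sodium bis(2-methoxyethoxy)aluminium dihydride, [Na+].COCCO[AlH2-]OCCOC (its atoms stay in intermediate 10 only)
Why: The same alkoxide-directed trans-hydroalumination–iodination as in step 2 acts on the propargylic triple bond only, because the silyl-capped enyne cannot form the five-membered alanate and should stay intact at low temperature.

Step 7
Reactants: 11 (2Z,4R,5E)-1-[(tert-butyldimethylsilyl)oxy]-2-iodo-6-{[(4-methoxybenzyl)oxy]methyl}-8-(trimethylsilyl)octa-2,5-dien-7-yn-4-ol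
Product: 12 (5R)-3-{[(tert-butyldimethylsilyl)oxy]methyl}-5-[(1E)-2-{[(4-methoxybenzyl)oxy]methyl}-4-(trimethylsilyl)but-1-en-3-yn-1-yl]furan-2(5H)-one
Conditions: Pd(PPh3)2Cl2 (5 mol %), CO (1 atm), iPr2NEt, THF, rt
Reagents that add atoms: carbon monoxide, [C-]#[O+]
Why: Carbonylative lactonisation, in which zerovalent palladium inserts into the C–I bond, CO inserts and the cis hydroxyl traps the acyl-palladium, closes the lactone ring; the hindered amine and ambient temperature are chosen to spare the base-labile C-6 centre.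

Step 8
Reactants: 12 (5R)-3-{[(tert-butyldimethylsilyl)oxy]methyl}-5-[(1E)-2-{[(4-methoxybenzyl)oxy]methyl}-4-(trimethylsilyl)but-1-en-3-yn-1-yl]furan-2(5H)-one
Product: 13 (5R)-3-(bromomethyl)-5-[(1E)-2-{[(4-methoxybenzyl)oxy]methyl}-4-(trimethylsilyl)but-1-en-3-yn-1-yl]furan-2(5H)-one
Conditions: Ph3PBr2, CH2Cl2, 0 °C to rt
Reagents that add atoms: triphenylphosphine dibromide, BrP(Br)(c1ccccc1)(c1ccccc1)c1ccccc1
Why: Direct conversion of a primary allylic silyl ether into the bromide through the alkoxyphosphonium salt, conditions under which the benzylic ether and the silyl alkyne should be inert.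

Step 9
Reactants: 14 (S)-2-methylglycidol [(2S)-(2-methyloxiran-2-yl)methanol]; 15 vinylmagnesium bromide
Product: 16 (2R)-2-methylpent-4-ene-1,2-diol
Conditions: CH2=CHMgBr (3 equiv), CuI (10 mol %), THF, −30 °C to 0 °C
Reagents that add atoms: none
Why: Copper-catalysed Grignard opening of the 2,2-disubstituted epoxide at its CH2 terminus leaves the quaternary centre untouched, so the commercial epoxide supplies C-10 (the descriptor changes from S to R only through the priority rules).

Step 10
Reactants: 16 (2R)-2-methylpent-4-ene-1,2-diol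
Product: 17 (4R)-2,2,4-trimethyl-4-(prop-2-en-1-yl)-1,3-dioxolane
Conditions: Me2C(OMe)2, PPTS (cat.), CH2Cl2, rt
Reagents that add atoms: 2,2-dimethoxypropane, COC(C)(C)OC
Why: Acid-catalysed transketalisation ties the C-1 and C-10 oxygens into an acetonide that survives the zinc, acylation and iodination steps.

Step 11
Reactants: 17 (4R)-2,2,4-trimethyl-4-(prop-2-en-1-yl)-1,3-dioxolane
Product: 19 2-[(4R)-2,2,4-trimethyl-1,3-dioxolan-4-yl]acetaldehyde, via secondary ozonide 18 (not isolated)
Conditions: O3, CH2Cl2, −78 °C; then PPh3, −78 °C to rt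
Reagents that add atoms: ozone, [O-][O+]=O
Why: Ozonolysis of the terminal alkene with reductive work-up gives the C-8 aldehyde, the only other functionality being the inert acetonide.

Step 12
Reactants: 13 (5R)-3-(bromomethyl)-5-[(1E)-2-{[(4-methoxybenzyl)oxy]methyl}-4-(trimethylsilyl)but-1-en-3-yn-1-yl]furan-2(5H)-one; 19 2-[(4R)-2,2,4-trimethyl-1,3-dioxolan-4-yl]acetaldehyde
Product: 20 (4R,5R)-4-{(1S)-1-hydroxy-2-[(4R)-2,2,4-trimethyl-1,3-dioxolan-4-yl]ethyl}-5-[(1E)-2-{[(4-methoxybenzyl)oxy]methyl}-4-(trimethylsilyl)but-1-en-3-yn-1-yl]-3-methylideneoxolan-2-one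
Conditions: Zn, THF/sat. aq. NH4Cl, 0 °C to rt
Reagents that add atoms: none
Why: Barbier allylation in which the allylzinc from 13 adds through its ring carbon (SE2') anti to the C-5 alkenyl group on C-6 (6,7-trans), and a chair transition state with the ring-locked E allyl geometry and an equatorial aldehyde substituent should give the 7,8-anti (8S) carbinol.

Step 13
Reactants: 20 Barbier adduct (as named in step 12); 21 tiglic acid [(E)-2-methylbut-2-enoic acid]
Product: 23 8-O-tigloyl derivative of 20, via tiglic 2,4,6-trichlorobenzoic anhydride 22 (not isolated)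
Conditions: 2,4,6-Cl3C6H2COCl, Et3N, toluene, rt; then 20, DMAP, toluene, rt to 40 °C
Reagents that add atoms: 2,4,6-trichlorobenzoyl chloride, O=C(Cl)c1c(Cl)cc(Cl)cc1Cl (its acyl group is carried by intermediate 22 only)
Why: Yamaguchi esterification acylates the hindered C-8 alcohol with retention at carbon and keeps the E geometry of the tiglate.

Step 14
Reactants: 23 8-O-tigloyl derivative of 20
Product: 24 iodoalkyne analogue of 23 (C≡C–I in place of C≡C–SiMe3)
Conditions: N-iodosuccinimide, AgNO3 (10 mol %), acetone, rt, dark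
Reagents that add atoms: N-iodosuccinimide, O=C1CCC(=O)N1I
Why: Silver-catalysed iododesilylation turns the alkynylsilane directly into the iodoalkyne needed for the chromium-mediated ring closure.

Step 15
Reactants: 24 iodoalkyne analogue of 23
Product: 25 diol of 24 (C-1 CH2OH and tertiary C-10 OH free, R at C-10)
Conditions: AcOH/THF/H2O (3:1:1), 45 °C
Reagents that add atoms: none
Why: Mild acid hydrolysis of the acetonide should leave the PMB ether, the tiglate, the lactone and the iodoalkyne untouched.

Step 16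
Reactants: 25 diol of 24
Product: 26 α-hydroxy aldehyde (C-1 CHO, tertiary C-10 OH)
Conditions: IBX, DMSO, rt
Reagents that add atoms: none
Why: IBX oxidation converts the primary alcohol into the aldehyde, the tertiary hydroxyl cannot be oxidised, and IBX does not cleave the C-1/C-10 glycol bond.

Step 17
Reactants: 26 α-hydroxy aldehyde
Product: 27 ten-membered enyne diol: 1,10-dihydroxy-15-[(4-methoxybenzyl)oxy]-8-tigloyloxygermacra-4,11(13)-dien-2-yn-12,6-olide (6R,7R,8S,10R; C-3 and C-6 cis on C4=C5; C-1 epimers)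
Conditions: CrCl2 (8 equiv), NiCl2 (5 mol %), THF, rt, 2 mM, slow addition
Reagents that add atoms: none
Why: Nozaki–Hiyama–Kishi ring closure in which the alkynylchromium adds to the aldehyde at high dilution, a closure with precedent for strained ten-membered enediyne carbinols; the C-1 configuration is irrelevant because it is oxidised next.

Step 18
Reactants: 27 ten-membered enyne diol
Product: 29 15-O-(4-methoxybenzyl)lychnophorolide B, via macrocyclic hydroxy ynone 28 (not isolated)
Conditions: IBX, DMSO/THF, rt; aqueous work-up; then Ph3PAuNTf2 (5 mol %), toluene, rt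
Reagents that add atoms: none
Why: IBX oxidises the secondary propargylic C-1 carbinol (the tertiary C-10 hydroxyl is inert and the glycol bond is not cleaved) to the ten-membered enynone 28; the cationic monovalent gold complex then π-activates the C2≡C3 bond, the C-10 hydroxyl adds to C-3 anti to gold, and protodeauration gives the 3(2H)-furanone. The closest known reaction type is the gold-catalysed cycloisomerisation of acyclic α'-hydroxy ynones to 3(2H)-furanones, run here across a ring. The ring (O, C-3, C-2, C-1, C-10) closes in 5-endo-dig mode and turns the cycloalkyne into the oxygen-bridged bicycle, so loss of the bent triple bond from the ten-membered ring and formation of the vinylogous ester should both drive it. No stereocentre is created: C-10 comes from 14 and cannot epimerise, C-6 to C-8 are untouched, and the new C2=C3 bond must have oxygen and C-1 cis in the five-membered ring. The step needs O–C-3 bond formation in preference to 1,6-addition at C-5 and to reaction at the methylene lactone or tiglate; the first is secured by the tether (attack at C-5 would need a seven-membered ring) and the second by a carbophilic, non-basic catalyst and the absence of other free nucleophiles (C-8 acylated, C-15 a PMB ether).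

Step 19
Reactants: 29 15-O-(4-methoxybenzyl)lychnophorolide B
Product: 30 lychnophorolide B
Conditions: DDQ, CH2Cl2/pH 7 phosphate buffer, 0 °C to rt
Reagents that add atoms: none
Why: Oxidative cleavage of the PMB ether by DDQ is neutral and should spare the electron-poor dienone, the methylene lactone and the tiglate.

**Compound list**
1 | but-2-yne-1,4-diol | OCC#CCO | starting material
2 | 4-[(4-methoxybenzyl)oxy]but-2-yn-1-ol | COc1ccc(COCC#CCO)cc1 | intermediate
3 | cyclic sodium vinylalanate from 2 | [Na+].COCCO[Al-]1(OCCOC)OCC=C1COCc1ccc(OC)cc1 | intermediate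
4 | (Z)-3-iodo-4-[(4-methoxybenzyl)oxy]but-2-en-1-ol | OC/C=C(\I)COCc1ccc(OC)cc1 | intermediate
5 | ethynyltrimethylsilane | C#C[Si](C)(C)C | starting material
6 | (E)-3-{[(4-methoxybenzyl)oxy]methyl}-5-(trimethylsilyl)pent-2-en-4-yn-1-ol | OC/C=C(\C#C[Si](C)(C)C)COCc1ccc(OC)cc1 | intermediate
7 | (E)-3-{[(4-methoxybenzyl)oxy]methyl}-5-(trimethylsilyl)pent-2-en-4-ynal | O=C/C=C(\C#C[Si](C)(C)C)COCc1ccc(OC)cc1 | intermediate
8 | tert-butyldimethyl(prop-2-yn-1-yloxy)silane | C#CCO[Si](C)(C)C(C)(C)C | starting material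
9 | (4R,5E)-1-[(tert-butyldimethylsilyl)oxy]-6-{[(4-methoxybenzyl)oxy]methyl}-8-(trimethylsilyl)oct-5-ene-2,7-diyn-4-ol | CC(C)(C)[Si](C)(C)OCC#C[C@H](O)/C=C(\C#C[Si](C)(C)C)COCc1ccc(OC)cc1 | intermediate
10 | cyclic sodium vinylalanate from 9 | [Na+].COCCO[Al-]1(OCCOC)O[C@H](/C=C(\C#C[Si](C)(C)C)COCc2ccc(OC)cc2)C=C1CO[Si](C)(C)C(C)(C)C | intermediate
11 | (2Z,4R,5E)-1-[(tert-butyldimethylsilyl)oxy]-2-iodo-6-{[(4-methoxybenzyl)oxy]methyl}-8-(trimethylsilyl)octa-2,5-dien-7-yn-4-ol | CC(C)(C)[Si](C)(C)OC/C(I)=C/[C@H](O)/C=C(\C#C[Si](C)(C)C)COCc1ccc(OC)cc1 | intermediate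
12 | (5R)-3-{[(tert-butyldimethylsilyl)oxy]methyl}-5-[(1E)-2-{[(4-methoxybenzyl)oxy]methyl}-4-(trimethylsilyl)but-1-en-3-yn-1-yl]furan-2(5H)-one | O=C1O[C@H](/C=C(\C#C[Si](C)(C)C)COCc2ccc(OC)cc2)C=C1CO[Si](C)(C)C(C)(C)C | intermediate
13 | (5R)-3-(bromomethyl)-5-[(1E)-2-{[(4-methoxybenzyl)oxy]methyl}-4-(trimethylsilyl)but-1-en-3-yn-1-yl]furan-2(5H)-one | O=C1O[C@H](/C=C(\C#C[Si](C)(C)C)COCc2ccc(OC)cc2)C=C1CBr | intermediate
14 | (S)-2-methylglycidol | OC[C@@]1(C)CO1 | starting material
15 | vinylmagnesium bromide | C=C[Mg]Br | starting material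
16 | (2R)-2-methylpent-4-ene-1,2-diol | C=CC[C@@](C)(O)CO | intermediate
17 | (4R)-2,2,4-trimethyl-4-(prop-2-en-1-yl)-1,3-dioxolane | C=CC[C@]1(C)COC(C)(C)O1 | intermediate
18 | secondary ozonide of 17 (3-{[(4R)-2,2,4-trimethyl-1,3-dioxolan-4-yl]methyl}-1,2,4-trioxolane) | C1(OOCO1)C[C@]2(C)COC(C)(C)O2 | intermediate
19 | 2-[(4R)-2,2,4-trimethyl-1,3-dioxolan-4-yl]acetaldehyde | O=CC[C@]1(C)COC(C)(C)O1 | intermediate
20 | (4R,5R)-4-{(1S)-1-hydroxy-2-[(4R)-2,2,4-trimethyl-1,3-dioxolan-4-yl]ethyl}-5-[(1E)-2-{[(4-methoxybenzyl)oxy]methyl}-4-(trimethylsilyl)but-1-en-3-yn-1-yl]-3-methylideneoxolan-2-one | C=C1C(=O)O[C@H](/C=C(\C#C[Si](C)(C)C)COCc2ccc(OC)cc2)[C@H]1[C@@H](O)C[C@]3(C)COC(C)(C)O3 | intermediate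
21 | tiglic acid | C/C=C(\C)C(=O)O | starting material
22 | tiglic 2,4,6-trichlorobenzoic anhydride | C/C=C(\C)C(=O)OC(=O)c1c(Cl)cc(Cl)cc1Cl | intermediate
23 | 8-O-tigloyl derivative of 20 | C=C1C(=O)O[C@H](/C=C(\C#C[Si](C)(C)C)COCc2ccc(OC)cc2)[C@H]1[C@@H](OC(=O)/C(C)=C/C)C[C@]3(C)COC(C)(C)O3 | intermediate
24 | iodoalkyne analogue of 23 | C=C1C(=O)O[C@H](/C=C(\C#CI)COCc2ccc(OC)cc2)[C@H]1[C@@H](OC(=O)/C(C)=C/C)C[C@]3(C)COC(C)(C)O3 | intermediate
25 | diol of 24 (C-1 CH2OH, C-10 OH) | C=C1C(=O)O[C@H](/C=C(\C#CI)COCc2ccc(OC)cc2)[C@H]1[C@@H](OC(=O)/C(C)=C/C)C[C@@](C)(O)CO | intermediate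
26 | α-hydroxy aldehyde (C-1 CHO, C-10 OH) | C=C1C(=O)O[C@H](/C=C(\C#CI)COCc2ccc(OC)cc2)[C@H]1[C@@H](OC(=O)/C(C)=C/C)C[C@@](C)(O)C=O | intermediate
27 | ten-membered enyne diol (C-1 epimers) | C=C1C(=O)O[C@@H]2/C=C(/COCc3ccc(OC)cc3)C#CC(O)[C@](C)(O)C[C@H](OC(=O)/C(C)=C/C)[C@@H]12 | intermediate
28 | ten-membered 10-hydroxy-1-oxo-2-yne (hydroxy ynone) | C=C1C(=O)O[C@@H]2/C=C(/COCc3ccc(OC)cc3)C#CC(=O)[C@](C)(O)C[C@H](OC(=O)/C(C)=C/C)[C@@H]12 | intermediate
29 | 15-O-(4-methoxybenzyl)lychnophorolide B | C=C1C(=O)O[C@@H]2/C=C(/COCc3ccc(OC)cc3)C4=CC(=O)[C@@](C)(C[C@H](OC(=O)/C(C)=C/C)[C@@H]12)O4 | intermediate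
30 | lychnophorolide B | C=C1C(=O)O[C@@H]2/C=C(/CO)C3=CC(=O)[C@@](C)(C[C@H](OC(=O)/C(C)=C/C)[C@@H]12)O3 | target

**Step count**
Total: 19 steps. Longest linear sequence: 16 steps (steps 1–8, then 12–19); steps 9–11 make the second fragment.

**Steps most likely to fail**

Step 17. The ring closure may stall or give oligomers because the bent enyne geometry is hard to reach from the organochromium intermediate, and the free α-hydroxy aldehyde may degrade by ketol rearrangement while waiting. The fallback sets out from 23 and keeps the alkyne as its silane. Acetonide hydrolysis would give the silylalkyne diol F2, IBX the silylalkyne hydroxy aldehyde F3, and the ring would be closed by fluoride-triggered desilylative alkynylation (Bu4N[Ph3SiF2], THF, high dilution), a Lewis-base activation of silicon in place of the reductive generation of an organochromium. Aqueous work-up returns the route to 27.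

Step 18. The strained hydroxy ynone may decompose or be over-oxidised before it cyclises. The fallback sets out from 27 and reverses the order of events. A 5-endo-dig hydroalkoxylation at the diol oxidation level (Ph3PAuNTf2 or AgOTf, buffered with 2,6-di-tert-butylpyridine) would give the bridged dihydrofuranol F1, and MnO2 oxidation of its enol-ether allylic alcohol would return the route to 29 without passing through the free ynone.

Step 12. Simple diastereoselection in the allylzinc addition may favour the syn adduct, giving the wrong configuration at C-8. The fallback sets out from 13 and 19. The 8-epi adduct F4 would be esterified with inversion by a Mitsunobu reaction with tiglic acid 21 (PPh3, DIAD, THF), which installs the ester and corrects C-8 at once, and the route is rejoined at 23.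

**Further compounds**
F1 | step 18 | bridged dihydrofuranol (1-hydroxy analogue of 29, C-1 epimers) | C=C1C(=O)O[C@@H]2/C=C(/COCc3ccc(OC)cc3)C4=CC(O)[C@@](C)(C[C@H](OC(=O)/C(C)=C/C)[C@@H]12)O4
F2 | step 17 | silylalkyne diol (trimethylsilyl analogue of 25) | C=C1C(=O)O[C@H](/C=C(\C#C[Si](C)(C)C)COCc2ccc(OC)cc2)[C@H]1[C@@H](OC(=O)/C(C)=C/C)C[C@@](C)(O)CO
F3 | step 17 | silylalkyne hydroxy aldehyde (trimethylsilyl analogue of 26) | C=C1C(=O)O[C@H](/C=C(\C#C[Si](C)(C)C)COCc2ccc(OC)cc2)[C@H]1[C@@H](OC(=O)/C(C)=C/C)C[C@@](C)(O)C=O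
F4 | step 12 | 8-epi adduct (1R carbinol epimer of 20) | C=C1C(=O)O[C@H](/C=C(\C#C[Si](C)(C)C)COCc2ccc(OC)cc2)[C@H]1[C@H](O)C[C@]3(C)COC(C)(C)O3
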